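Two questions stand on this flask, and both ask how strongly the rate of making target answers to the charge of free catalyst.

| setting | east | flask |
|---|---|---|
| substrate | 0.15 M | 0.10 M |
| gas | 6.3 mM (held) | 6.3 mM (held) |
| free catalyst | 0.50 mM | 0.50 mM |
| remark | run made earlier |  |

east run (percent of the substrate charged)

| time / s | target / % | substrate / % |
|---|---|---|
| 15.0 | 11.1 | 88.9 |
| 30.0 | 22.3 | 77.7 |
| 40.0 | 28.2 | 70.4 |
| 60.0 | 44.0 | 56.4 |
| 80.0 | 57.5 | 42.4 |

(each reading ± 0.5 percentage points)

* apparent order in free catalyst when 30% of the substrate are converted (percent change of the rate of making target for one percent more free catalyst charged)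
* factor on the rate of making target when 30% of the substrate are converted if free catalyst is charged twice over

- at the start none of the gas is in solution
- no earlier run changes the charge of free catalyst; that part of a forecast is a guess

In the east run, target reaches 57.5% at 80.0 s along a nearly straight line, a reading of 1.08 mM s⁻¹. Two chemists read this plateau differently.

The first says the catalyst is kept busy by substrate, so the rate goes with the catalyst: order 1, factor 2. The second says gas transfer is the rate-limiting step, so more catalyst gains nothing: order 0, factor 1.

Both can use one reckoning of mine, which assumes one gas per target. Gas enters the solution at a transfer coefficient times the gap to saturation, and that supply is greatest in a solution empty of gas. Dividing the rate by the saturation concentration removes the concentration units and gives 0.171 s⁻¹, the needed transfer coefficient, the lowest coefficient at which supply can match the plateau. Put as a time constant, a saturated solution holds 5.85 s of consumption. With a coefficient above that, the share of saturation missing at steady supply is the needed coefficient over the actual one.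

At this rate, the first chemist's order belongs to a small missing share, where the solution stays close to saturation. The second's belongs to a share near one. The readings do not give the coefficient.

The forecast sides with the second, “I lean towards transfer limitation”, but hedges: order 0.3 and factor 1.25.

For this flask the simulation gives order 0.18 and factor 1.07, each lower than the forecast's value, and the second chemist wins.

    catalyst intermediate C ⇌ catalyst intermediate D (K = 0.990, k = 1200 s⁻¹)
    substrate + catalyst intermediate A → catalyst intermediate B (k = 410 L mol⁻¹ s⁻¹)
    coupling partner + free catalyst ⇌ catalyst intermediate A (K = 3700 L mol⁻¹, k = 28000 L mol⁻¹ s⁻¹)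
    catalyst intermediate B → released group + catalyst intermediate C (k = 12.0 s⁻¹)
    catalyst intermediate D → free catalyst + target (k = 14.0 s⁻¹)
    gas ⇌ coupling partner, rate k6*(csat - [coupling partner]) (kL = 0.190 s⁻¹)
    free catalyst ⇌ dormant form (K = 2.50, k = 0.0370 s⁻¹)

With the transfer coefficient 0.19 s⁻¹, the east run's needed coefficient 0.171 s⁻¹ puts that run's missing share at 90.1%. This flask has 39.4% target at 0.600 min, an average of 1.10 mM s⁻¹ since the start. At that time c(coupling partner), the dissolved gas, is 6.00 × 10⁻⁴ M against a saturation of 6.3 mM, so 90.5% of saturation is missing.

The numbers in the tables were computed on assumed constants; noise was put on by code.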